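**Retrosynthetic overview**

1. Local numbering: C1 methyl-bearing ring-fusion carbon, C2 CH–O-angelate, C3 CH2, C4 C(OH)(i-Pr), C5 ring-fusion CH, C6 CH–O-anisate, C7 CH2, C8(CH3)=C9H, C10 CH2; ring A = C1–C5, ring B = C1, C5–C10. The C2 and C6 esters go on last; C6–OH comes from a C4–OH-directed reduction of a ring B β,γ-enone.
2. Ring B (formed second): C6–C7 by Dieckmann-type acylation of a (Z)-allylic sulfone anion on the C5 methyl ester, then reductive desulfonylation.
3. Ring A (formed first, key disconnection C4–C5): the strategy rests on the tertiary carbinol C4 of five-membered ring A being bonded to C5, which sits beside quaternary C1. A C5 rhodium carbenoid without β-hydrogen, made from an acyclic α-diazo ester, inserts into the C4–H bond of a secondary silyl ether with retention.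
4. Acyclic chain: C4 by Noyori hydrogenation, C2 by 1,3-anti reduction, quaternary C1 by two Fráter–Seebach alkylations (allylic bromide, then MeI). Arndt–Eistert homologation and diazo transfer supply C5/C6. The acidic allylic sulfone is installed only after the last strong-base step; until then the C7 oxygen travels as a pivalate.
5. Side chain C7–C10: (Z)-allylic bromide from a Still–Gennari olefination.

Key step: step 17

Remark: C1–C10 in the text are the local numbers above; locants and descriptors inside compound names follow the nomenclature of each compound.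

**Route**

Step 1
Reactants: 1 (tert-butyldimethylsilyloxy)acetaldehyde; 2 ethyl 2-[bis(2,2,2-trifluoroethoxy)phosphoryl]propanoate
Product: 3 ethyl (2Z)-4-[(tert-butyldimethylsilyl)oxy]-2-methylbut-2-enoate
Conditions: KN(SiMe3)2, 18-crown-6, THF, −78 °C
Reagents that add atoms: none
Why: Still–Gennari olefination; the electron-poor phosphonate makes elimination of the first adduct fast, so the trisubstituted alkene should form with the ester carbon (C7) cis to the CH2O carbon (C10), the geometry ring B needs.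

Step 2
Reactants: 3 ethyl (2Z)-4-[(tert-butyldimethylsilyl)oxy]-2-methylbut-2-enoate
Product: 4 (2Z)-4-[(tert-butyldimethylsilyl)oxy]-2-methylbut-2-en-1-ol
Conditions: iBu2AlH, CH2Cl2, −78 °C
Reagents that add atoms: none
Why: 1,2-reduction of the enoate by the aluminium hydride gives the allylic alcohol and leaves the alkene geometry untouched.

Step 3
Reactants: 4 (2Z)-4-[(tert-butyldimethylsilyl)oxy]-2-methylbut-2-en-1-ol
Product: 5 (2Z)-4-[(tert-butyldimethylsilyl)oxy]-2-methylbut-2-en-1-yl pivalate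
Conditions: PivCl, pyridine, DMAP (cat.), CH2Cl2, 0 °C to rt
Reagents that add atoms: pivaloyl chloride CC(C)(C)C(=O)Cl
Why: DMAP-catalysed acylation; the pivalate has no α-hydrogen and is hindered, so it should survive the amide bases and enolates used later.

Step 4
Reactants: 5 (2Z)-4-[(tert-butyldimethylsilyl)oxy]-2-methylbut-2-en-1-yl pivalate
Product: 6 (2Z)-4-bromo-2-methylbut-2-en-1-yl pivalate
Conditions: Ph3PBr2, CH2Cl2, 0 °C
Reagents that add atoms: triphenylphosphine dibromide BrP(Br)(c1ccccc1)(c1ccccc1)c1ccccc1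
Why: Direct bromination of a silyl ether with triphenylphosphine dibromide; bromide displaces the oxyphosphonium group by SN2 at the primary allylic carbon, which should keep the Z geometry.

Step 5
Reactants: 7 methyl 4-methyl-3-oxopentanoate
Product: 8 methyl (3R)-3-hydroxy-4-methylpentanoate
Conditions: H2 (50 atm), RuCl2[(S)-BINAP] (cat.), MeOH, 50 °C
Reagents that add atoms: none
Why: Noyori asymmetric hydrogenation of a β-keto ester; the (S)-BINAP catalyst should deliver hydrogen to the face that gives the (R)-carbinol, which becomes C4.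

Step 6
Reactants: 8 methyl (3R)-3-hydroxy-4-methylpentanoate; 9 tert-butyl acetate
Product: 10 tert-butyl (5R)-5-hydroxy-6-methyl-3-oxoheptanoate
Conditions: 9 (4 equiv), LiN(iPr)2 (4 equiv), THF, −78 °C; then 8, −78 to −20 °C
Reagents that add atoms: none
Why: Crossed Claisen condensation with excess lithium enolate; the substrate travels as its alkoxide, which prevents β-elimination and leaves the carbinol centre untouched.

Step 7
Reactants: 10 tert-butyl (5R)-5-hydroxy-6-methyl-3-oxoheptanoate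
Product: 11 tert-butyl (3R,5R)-3,5-dihydroxy-6-methylheptanoate
Conditions: Me4NBH(OAc)3, AcOH/MeCN, −30 °C
Reagents that add atoms: none
Why: Evans–Saksena reduction; the borohydride bound to the C4 oxygen delivers hydride intramolecularly through a chair transition state, which should give the 1,3-anti diol and so set C2 from C4.

Step 8
Reactants: 11 tert-butyl (3R,5R)-3,5-dihydroxy-6-methylheptanoate; 6 (2Z)-4-bromo-2-methylbut-2-en-1-yl pivalate
Product: 12 tert-butyl (2R,3R,5R)-3,5-dihydroxy-6-methyl-2-[(2Z)-3-methyl-4-(pivaloyloxy)but-2-en-1-yl]heptanoate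
Conditions: LiN(iPr)2 (3.3 equiv), THF, −78 to −20 °C; then 6, DMPU, −78 to −20 °C
Reagents that add atoms: none
Why: Fráter–Seebach alkylation; the chelated lithium alkoxide–enolate (the C4 alkoxide is a spectator and the tert-butyl ester resists lactonisation) is C-allylated by SN2 at the primary allylic bromide, and the new C1 centre, formed anti to the C2 oxygen, is made planar again in step 9.

Step 9
Reactants: 12 tert-butyl (2R,3R,5R)-3,5-dihydroxy-6-methyl-2-[(2Z)-3-methyl-4-(pivaloyloxy)but-2-en-1-yl]heptanoate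
Product: 13 tert-butyl (2S,3R,5R)-3,5-dihydroxy-2,6-dimethyl-2-[(2Z)-3-methyl-4-(pivaloyloxy)but-2-en-1-yl]heptanoate
Conditions: LiN(iPr)2 (3.5 equiv), THF, −78 to −10 °C; then MeI, DMPU, −78 to −10 °C
Reagents that add atoms: iodomethane CI
Why: Second Fráter–Seebach alkylation; in the six-membered lithium chelate of the C2 alkoxide and the tetrasubstituted enolate, iodomethane should approach the face anti to the C3 chain, so methyl takes the position anti to the C2 oxygen and the side chain moves syn, which sets quaternary C1 as required.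

Step 10
Reactants: 13 tert-butyl (2S,3R,5R)-3,5-dihydroxy-2,6-dimethyl-2-[(2Z)-3-methyl-4-(pivaloyloxy)but-2-en-1-yl]heptanoate
Product: 14 tert-butyl (2S,3R,5R)-3-hydroxy-2,6-dimethyl-2-[(2Z)-3-methyl-4-(pivaloyloxy)but-2-en-1-yl]-5-[(triethylsilyl)oxy]heptanoate
Conditions: Et3SiCl (1.05 equiv), imidazole, CH2Cl2, −20 °C
Reagents that add atoms: chlorotriethylsilane CC[Si](Cl)(CC)CC
Why: Silylation under steric control; the C4 hydroxyl should react well before the C2 hydroxyl, which is neopentyl-like beside quaternary C1.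

Step 11
Reactants: 14 tert-butyl (2S,3R,5R)-3-hydroxy-2,6-dimethyl-2-[(2Z)-3-methyl-4-(pivaloyloxy)but-2-en-1-yl]-5-[(triethylsilyl)oxy]heptanoate
Product: 16 (2S,3R,5R)-3-[(tert-butyldimethylsilyl)oxy]-2,6-dimethyl-2-[(2Z)-3-methyl-4-(pivaloyloxy)but-2-en-1-yl]-5-[(triethylsilyl)oxy]heptanoic acid, via silyl ester 15 (not isolated)
Conditions: TBSOTf (3 equiv), 2,6-lutidine, CH2Cl2, 0 °C to rt; then K2CO3 (cat.), MeOH/H2O, 0 °C
Reagents that add atoms: tert-butyldimethylsilyl trifluoromethanesulfonate CC(C)(C)[Si](C)(C)OS(=O)(=O)C(F)(F)F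
Why: The silyl triflate silylates the hindered C2 hydroxyl and cleaves the tert-butyl ester to the silyl ester with loss of isobutene; mild hydrolysis of the labile silyl ester then frees the acid.

Step 12
Reactants: 16 (2S,3R,5R)-3-[(tert-butyldimethylsilyl)oxy]-2,6-dimethyl-2-[(2Z)-3-methyl-4-(pivaloyloxy)but-2-en-1-yl]-5-[(triethylsilyl)oxy]heptanoic acid
Product: 18 (3S,4R,6R)-4-[(tert-butyldimethylsilyl)oxy]-1-diazo-3,7-dimethyl-3-[(2Z)-3-methyl-4-(pivaloyloxy)but-2-en-1-yl]-6-[(triethylsilyl)oxy]octan-2-one, via acid chloride 17 (not isolated)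
Conditions: 1-chloro-N,N,2-trimethylprop-1-en-1-amine, CH2Cl2, 0 °C; then CH2N2 (excess), Et2O, 0 °C
Reagents that add atoms: 1-chloro-N,N,2-trimethylprop-1-en-1-amine CC(C)=C(Cl)N(C)C (chlorine of 17 only); diazomethane C=[N+]=[N-]
Why: First stage of the Arndt–Eistert homologation; the chloroenamine makes the hindered acid chloride under neutral conditions that spare the silyl ethers, and diazomethane is acylated to the diazoketone.

Step 13
Reactants: 18 (3S,4R,6R)-4-[(tert-butyldimethylsilyl)oxy]-1-diazo-3,7-dimethyl-3-[(2Z)-3-methyl-4-(pivaloyloxy)but-2-en-1-yl]-6-[(triethylsilyl)oxy]octan-2-one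
Product: 19 methyl (3R,4R,6R)-4-[(tert-butyldimethylsilyl)oxy]-3,7-dimethyl-3-[(2Z)-3-methyl-4-(pivaloyloxy)but-2-en-1-yl]-6-[(triethylsilyl)oxy]octanoate
Conditions: PhCO2Ag (cat.), Et3N, MeOH/THF, −25 °C to rt, dark
Reagents that add atoms: methanol CO
Why: Wolff rearrangement; quaternary C1 migrates with retention and methanol traps the ketene, so the new CH2 is C5 and the ester carbon is C6.

Step 14
Reactants: 19 methyl (3R,4R,6R)-4-[(tert-butyldimethylsilyl)oxy]-3,7-dimethyl-3-[(2Z)-3-methyl-4-(pivaloyloxy)but-2-en-1-yl]-6-[(triethylsilyl)oxy]octanoate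
Product: 21 methyl (3R,4R,6R)-4-[(tert-butyldimethylsilyl)oxy]-2-diazo-3,7-dimethyl-3-[(2Z)-3-methyl-4-(pivaloyloxy)but-2-en-1-yl]-6-[(triethylsilyl)oxy]octanoate, via trifluoroacetyl ester 20 (not isolated)
Conditions: LiN(iPr)2, THF, −78 °C; CF3CO2CH2CF3; then MsN3, Et3N, H2O (1 equiv), MeCN, rt
Reagents that add atoms: 2,2,2-trifluoroethyl trifluoroacetate O=C(OCC(F)(F)F)C(F)(F)F (trifluoroacetyl of 20 only); methanesulfonyl azide CS(=O)(=O)N=[N+]=[N-]
Why: Regitz diazo transfer in its detrifluoroacetylative form; Claisen trifluoroacetylation activates C5, the only enolisable position, and the sulfonyl azide then transfers N2 with loss of the trifluoroacetyl group.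

Step 15
Reactants: 21 methyl (3R,4R,6R)-4-[(tert-butyldimethylsilyl)oxy]-2-diazo-3,7-dimethyl-3-[(2Z)-3-methyl-4-(pivaloyloxy)but-2-en-1-yl]-6-[(triethylsilyl)oxy]octanoate
Product: 22 methyl (3R,4R,6R)-4-[(tert-butyldimethylsilyl)oxy]-2-diazo-3-[(2Z)-4-hydroxy-3-methylbut-2-en-1-yl]-3,7-dimethyl-6-[(triethylsilyl)oxy]octanoate
Conditions: NaOMe (0.3 equiv), MeOH, 0 °C to rt
Reagents that add atoms: none
Why: Transesterification removes the pivalate; the diazo ester has no α-hydrogen and its own methanolysis is degenerate, so it should be inert to methoxide.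

Step 16
Reactants: 22 methyl (3R,4R,6R)-4-[(tert-butyldimethylsilyl)oxy]-2-diazo-3-[(2Z)-4-hydroxy-3-methylbut-2-en-1-yl]-3,7-dimethyl-6-[(triethylsilyl)oxy]octanoate; 23 sodium benzenesulfinate
Product: 25 methyl (3R,4R,6R)-4-[(tert-butyldimethylsilyl)oxy]-2-diazo-3,7-dimethyl-3-[(2Z)-3-methyl-4-(phenylsulfonyl)but-2-en-1-yl]-6-[(triethylsilyl)oxy]octanoate, via allylic mesylate 24 (not isolated)
Conditions: MsCl, Et3N, CH2Cl2, −20 °C; then 23, DMF, rt
Reagents that add atoms: methanesulfonyl chloride CS(=O)(=O)Cl (mesyl group of 24 only)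
Why: Sulfonylation then SN2 S-alkylation of the sulfinate at the primary allylic carbon, which keeps the Z alkene; the sulfone comes in only now because its CH2 is more acidic than any ester and would not survive the enolate steps.

Step 17
Reactants: 25 methyl (3R,4R,6R)-4-[(tert-butyldimethylsilyl)oxy]-2-diazo-3,7-dimethyl-3-[(2Z)-3-methyl-4-(phenylsulfonyl)but-2-en-1-yl]-6-[(triethylsilyl)oxy]octanoate
Product: 26 methyl (1R,2R,3R,5R)-3-[(tert-butyldimethylsilyl)oxy]-2-methyl-2-[(2Z)-3-methyl-4-(phenylsulfonyl)but-2-en-1-yl]-5-(propan-2-yl)-5-[(triethylsilyl)oxy]cyclopentane-1-carboxylate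
Conditions: Rh2(OAc)4 (1 mol %), CH2Cl2, rt, slow addition of 25 at high dilution
Reagents that add atoms: none
Why: Rh2(OAc)4 expels N2 from 25 to give an electrophilic rhodium carbenoid at C5 which, lacking any β-hydrogen because C1 is quaternary, inserts into the C4–H bond through a concerted, asynchronous three-centre transition state with hydride-transfer character; the closest known reaction type is the rhodium-mediated intramolecular 1,5 C–H insertion of α-diazo esters to cyclopentanecarboxylates, here at a C–H bond activated by an adjacent ether oxygen. Ring A closes in the 1,5 mode through a chair-like array of C5, C1, C2, C3, C4 and the migrating hydrogen. C4 becomes the tertiary silyl-protected carbinol with retention, C5 taking the place of the hydrogen, so its configuration is that of the carbinol set in step 5. C5 is set by the orientation of the ester in that array, which should lie trans to the isopropyl group and the C10 chain, that is cis to the C4 oxygen and the C1 methyl, the arrangement that should also be the more stable one. The step needs insertion at C4–H rather than at other C–H bonds, cyclopropanation, ylide formation or alkyl shift: the silyloxy group activates the C4 methine, the sulfonyl group deactivates the C7–H bonds and the C8=C9 alkene, bulky silyl ethers are poor ylide donors, every other C–H bond would need a three-, four- or six-membered closure, and slow addition suppresses carbene dimerisation.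

Step 18
Reactants: 26 methyl (1R,2R,3R,5R)-3-[(tert-butyldimethylsilyl)oxy]-2-methyl-2-[(2Z)-3-methyl-4-(phenylsulfonyl)but-2-en-1-yl]-5-(propan-2-yl)-5-[(triethylsilyl)oxy]cyclopentane-1-carboxylate
Product: 27 (1R,3R,3aR,8aR)-1-[(tert-butyldimethylsilyl)oxy]-6,8a-dimethyl-5-(phenylsulfonyl)-3-(propan-2-yl)-3-[(triethylsilyl)oxy]-2,3,3a,5,8,8a-hexahydroazulen-4(1H)-one (epimers at the sulfonyl-bearing carbon)
Conditions: LiN(SiMe3)2 (2.5 equiv), THF, −78 to 0 °C; AcOH quench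
Reagents that add atoms: none
Why: Dieckmann-type acylation; the silylamide deprotonates only the allylic sulfone CH2 (C7), whose anion attacks the C6 ester through its α-carbon to close seven-membered ring B, and the product is held as its stabilised enolate, which protects C5 and the trans ring fusion.

Step 19
Reactants: 27 (1R,3R,3aR,8aR)-1-[(tert-butyldimethylsilyl)oxy]-6,8a-dimethyl-5-(phenylsulfonyl)-3-(propan-2-yl)-3-[(triethylsilyl)oxy]-2,3,3a,5,8,8a-hexahydroazulen-4(1H)-one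
Product: 28 (1R,3R,3aR,8aR)-1-[(tert-butyldimethylsilyl)oxy]-6,8a-dimethyl-3-(propan-2-yl)-3-[(triethylsilyl)oxy]-2,3,3a,5,8,8a-hexahydroazulen-4(1H)-one
Conditions: SmI2, THF/MeOH, −78 °C
Reagents that add atoms: none
Why: Reductive desulfonylation of a β-keto sulfone by single-electron transfer; kinetic protonation of the samarium dienolate at C7 should give the β,γ-enone and leave C5 untouched.

Step 20
Reactants: 28 (1R,3R,3aR,8aR)-1-[(tert-butyldimethylsilyl)oxy]-6,8a-dimethyl-3-(propan-2-yl)-3-[(triethylsilyl)oxy]-2,3,3a,5,8,8a-hexahydroazulen-4(1H)-one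
Product: 29 (1R,3R,3aR,8aR)-1-[(tert-butyldimethylsilyl)oxy]-3-hydroxy-6,8a-dimethyl-3-(propan-2-yl)-2,3,3a,5,8,8a-hexahydroazulen-4(1H)-one
Conditions: HF·pyridine, pyridine, THF, 0 °C
Reagents that add atoms: none
Why: Fluoride-mediated desilylation under buffered conditions; the triethylsilyl ether should cleave well before the hindered secondary tert-butyldimethylsilyl ether, and the buffer guards against dehydration and enone conjugation.

Step 21
Reactants: 29 (1R,3R,3aR,8aR)-1-[(tert-butyldimethylsilyl)oxy]-3-hydroxy-6,8a-dimethyl-3-(propan-2-yl)-2,3,3a,5,8,8a-hexahydroazulen-4(1H)-one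
Product: 30 (1R,3R,3aS,4S,8aR)-1-[(tert-butyldimethylsilyl)oxy]-6,8a-dimethyl-3-(propan-2-yl)-1,2,3,3a,4,5,8,8a-octahydroazulene-3,4-diol
Conditions: Me4NBH(OAc)3, AcOH/MeCN, −30 °C
Reagents that add atoms: none
Why: Hydroxyl-directed (Evans–Saksena) reduction; the borohydride bound to the C4 oxygen, which lies on the lower face with the C5–C6 bond, should deliver hydride to the lower face of the C6 ketone and so give the 1,3-anti diol with the C6 configuration of the target.

Step 22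
Reactants: 30 (1R,3R,3aS,4S,8aR)-1-[(tert-butyldimethylsilyl)oxy]-6,8a-dimethyl-3-(propan-2-yl)-1,2,3,3a,4,5,8,8a-octahydroazulene-3,4-diol; 31 4-methoxybenzoyl chloride
Product: 32 (1R,3R,3aS,4S,8aR)-1-[(tert-butyldimethylsilyl)oxy]-3-hydroxy-6,8a-dimethyl-3-(propan-2-yl)-1,2,3,3a,4,5,8,8a-octahydroazulen-4-yl 4-methoxybenzoate
Conditions: 31, Et3N, DMAP, CH2Cl2, rt
Reagents that add atoms: none
Why: DMAP-catalysed acylation; only the secondary C6 hydroxyl should react, the C4 hydroxyl being tertiary and the C2 oxygen still silylated.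

Step 23
Reactants: 32 (1R,3R,3aS,4S,8aR)-1-[(tert-butyldimethylsilyl)oxy]-3-hydroxy-6,8a-dimethyl-3-(propan-2-yl)-1,2,3,3a,4,5,8,8a-octahydroazulen-4-yl 4-methoxybenzoate
Product: 33 (1R,3R,3aS,4S,8aR)-1,3-dihydroxy-6,8a-dimethyl-3-(propan-2-yl)-1,2,3,3a,4,5,8,8a-octahydroazulen-4-yl 4-methoxybenzoate
Conditions: HF (48% aq), MeCN, rt
Reagents that add atoms: none
Why: Acidic fluoride desilylation of the hindered secondary silyl ether; these conditions should avoid the acyl migration that a basic fluoride source could cause.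

Step 24
Reactants: 33 (1R,3R,3aS,4S,8aR)-1,3-dihydroxy-6,8a-dimethyl-3-(propan-2-yl)-1,2,3,3a,4,5,8,8a-octahydroazulen-4-yl 4-methoxybenzoate; 34 angelic acid, (2Z)-2-methylbut-2-enoic acid
Product: 35 (1R,3R,3aS,4S,8aR)-3-hydroxy-4-[(4-methoxybenzoyl)oxy]-6,8a-dimethyl-3-(propan-2-yl)-1,2,3,3a,4,5,8,8a-octahydroazulen-1-yl (2Z)-2-methylbut-2-enoate (CNP0204191.1)
Conditions: 34, 2,4,6-trichlorobenzoyl chloride, Et3N, toluene, rt; then 33, 80 °C
Reagents that add atoms: none
Why: Yamaguchi-type esterification through the mixed anhydride made in the flask; it acylates the hindered secondary C2 hydroxyl without base-induced Z-to-E isomerisation of the angelate, and the tertiary C4 hydroxyl should stay free.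

**Compound list**

1 | (tert-butyldimethylsilyloxy)acetaldehyde | O=CCO[Si](C)(C)C(C)(C)C | starting material
2 | ethyl 2-[bis(2,2,2-trifluoroethoxy)phosphoryl]propanoate | CCOC(=O)C(C)P(=O)(OCC(F)(F)F)OCC(F)(F)F | starting material
3 | ethyl (2Z)-4-[(tert-butyldimethylsilyl)oxy]-2-methylbut-2-enoate | CCOC(=O)/C(C)=C\CO[Si](C)(C)C(C)(C)C | intermediate
4 | (2Z)-4-[(tert-butyldimethylsilyl)oxy]-2-methylbut-2-en-1-ol | OC/C(C)=C\CO[Si](C)(C)C(C)(C)C | intermediate
5 | (2Z)-4-[(tert-butyldimethylsilyl)oxy]-2-methylbut-2-en-1-yl pivalate | CC(C)(C)C(=O)OC/C(C)=C\CO[Si](C)(C)C(C)(C)C | intermediate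
6 | (2Z)-4-bromo-2-methylbut-2-en-1-yl pivalate | CC(C)(C)C(=O)OC/C(C)=C\CBr | intermediate
7 | methyl 4-methyl-3-oxopentanoate | COC(=O)CC(=O)C(C)C | starting material
8 | methyl (3R)-3-hydroxy-4-methylpentanoate | COC(=O)C[C@@H](O)C(C)C | intermediate
9 | tert-butyl acetate | CC(=O)OC(C)(C)C | starting material
10 | tert-butyl (5R)-5-hydroxy-6-methyl-3-oxoheptanoate | CC(C)(C)OC(=O)CC(=O)C[C@@H](O)C(C)C | intermediate
11 | tert-butyl (3R,5R)-3,5-dihydroxy-6-methylheptanoate | CC(C)(C)OC(=O)C[C@H](O)C[C@@H](O)C(C)C | intermediate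
12 | tert-butyl (2R,3R,5R)-3,5-dihydroxy-6-methyl-2-[(2Z)-3-methyl-4-(pivaloyloxy)but-2-en-1-yl]heptanoate | CC(C)(C)OC(=O)[C@H](C/C=C(/C)COC(=O)C(C)(C)C)[C@H](O)C[C@@H](O)C(C)C | intermediate
13 | tert-butyl (2S,3R,5R)-3,5-dihydroxy-2,6-dimethyl-2-[(2Z)-3-methyl-4-(pivaloyloxy)but-2-en-1-yl]heptanoate | CC(C)(C)OC(=O)[C@@](C)(C/C=C(/C)COC(=O)C(C)(C)C)[C@H](O)C[C@@H](O)C(C)C | intermediate
14 | tert-butyl (2S,3R,5R)-3-hydroxy-2,6-dimethyl-2-[(2Z)-3-methyl-4-(pivaloyloxy)but-2-en-1-yl]-5-[(triethylsilyl)oxy]heptanoate | CC(C)(C)OC(=O)[C@@](C)(C/C=C(/C)COC(=O)C(C)(C)C)[C@H](O)C[C@@H](O[Si](CC)(CC)CC)C(C)C | intermediate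
15 | tert-butyldimethylsilyl (2S,3R,5R)-3-[(tert-butyldimethylsilyl)oxy]-2,6-dimethyl-2-[(2Z)-3-methyl-4-(pivaloyloxy)but-2-en-1-yl]-5-[(triethylsilyl)oxy]heptanoate | CC(C)(C)[Si](C)(C)OC(=O)[C@@](C)(C/C=C(/C)COC(=O)C(C)(C)C)[C@H](O[Si](C)(C)C(C)(C)C)C[C@@H](O[Si](CC)(CC)CC)C(C)C | intermediate
16 | (2S,3R,5R)-3-[(tert-butyldimethylsilyl)oxy]-2,6-dimethyl-2-[(2Z)-3-methyl-4-(pivaloyloxy)but-2-en-1-yl]-5-[(triethylsilyl)oxy]heptanoic acid | OC(=O)[C@@](C)(C/C=C(/C)COC(=O)C(C)(C)C)[C@H](O[Si](C)(C)C(C)(C)C)C[C@@H](O[Si](CC)(CC)CC)C(C)C | intermediate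
17 | (2S,3R,5R)-3-[(tert-butyldimethylsilyl)oxy]-2,6-dimethyl-2-[(2Z)-3-methyl-4-(pivaloyloxy)but-2-en-1-yl]-5-[(triethylsilyl)oxy]heptanoyl chloride | ClC(=O)[C@@](C)(C/C=C(/C)COC(=O)C(C)(C)C)[C@H](O[Si](C)(C)C(C)(C)C)C[C@@H](O[Si](CC)(CC)CC)C(C)C | intermediate
18 | (3S,4R,6R)-4-[(tert-butyldimethylsilyl)oxy]-1-diazo-3,7-dimethyl-3-[(2Z)-3-methyl-4-(pivaloyloxy)but-2-en-1-yl]-6-[(triethylsilyl)oxy]octan-2-one | [N-]=[N+]=CC(=O)[C@@](C)(C/C=C(/C)COC(=O)C(C)(C)C)[C@H](O[Si](C)(C)C(C)(C)C)C[C@@H](O[Si](CC)(CC)CC)C(C)C | intermediate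
19 | methyl (3R,4R,6R)-4-[(tert-butyldimethylsilyl)oxy]-3,7-dimethyl-3-[(2Z)-3-methyl-4-(pivaloyloxy)but-2-en-1-yl]-6-[(triethylsilyl)oxy]octanoate | COC(=O)C[C@@](C)(C/C=C(/C)COC(=O)C(C)(C)C)[C@H](O[Si](C)(C)C(C)(C)C)C[C@@H](O[Si](CC)(CC)CC)C(C)C | intermediate
20 | methyl (3R,4R,6R)-4-[(tert-butyldimethylsilyl)oxy]-3,7-dimethyl-3-[(2Z)-3-methyl-4-(pivaloyloxy)but-2-en-1-yl]-6-[(triethylsilyl)oxy]-2-(trifluoroacetyl)octanoate (C2 epimers) | COC(=O)C(C(=O)C(F)(F)F)[C@@](C)(C/C=C(/C)COC(=O)C(C)(C)C)[C@H](O[Si](C)(C)C(C)(C)C)C[C@@H](O[Si](CC)(CC)CC)C(C)C | intermediate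
21 | methyl (3R,4R,6R)-4-[(tert-butyldimethylsilyl)oxy]-2-diazo-3,7-dimethyl-3-[(2Z)-3-methyl-4-(pivaloyloxy)but-2-en-1-yl]-6-[(triethylsilyl)oxy]octanoate | COC(=O)C(=[N+]=[N-])[C@@](C)(C/C=C(/C)COC(=O)C(C)(C)C)[C@H](O[Si](C)(C)C(C)(C)C)C[C@@H](O[Si](CC)(CC)CC)C(C)C | intermediate
22 | methyl (3R,4R,6R)-4-[(tert-butyldimethylsilyl)oxy]-2-diazo-3-[(2Z)-4-hydroxy-3-methylbut-2-en-1-yl]-3,7-dimethyl-6-[(triethylsilyl)oxy]octanoate | COC(=O)C(=[N+]=[N-])[C@@](C)(C/C=C(/C)CO)[C@H](O[Si](C)(C)C(C)(C)C)C[C@@H](O[Si](CC)(CC)CC)C(C)C | intermediate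
23 | sodium benzenesulfinate | [Na+].[O-]S(=O)c1ccccc1 | starting material
24 | methyl (3R,4R,6R)-4-[(tert-butyldimethylsilyl)oxy]-2-diazo-3,7-dimethyl-3-[(2Z)-3-methyl-4-(methylsulfonyloxy)but-2-en-1-yl]-6-[(triethylsilyl)oxy]octanoate | COC(=O)C(=[N+]=[N-])[C@@](C)(C/C=C(/C)COS(C)(=O)=O)[C@H](O[Si](C)(C)C(C)(C)C)C[C@@H](O[Si](CC)(CC)CC)C(C)C | intermediate
25 | methyl (3R,4R,6R)-4-[(tert-butyldimethylsilyl)oxy]-2-diazo-3,7-dimethyl-3-[(2Z)-3-methyl-4-(phenylsulfonyl)but-2-en-1-yl]-6-[(triethylsilyl)oxy]octanoate | COC(=O)C(=[N+]=[N-])[C@@](C)(C/C=C(/C)CS(=O)(=O)c1ccccc1)[C@H](O[Si](C)(C)C(C)(C)C)C[C@@H](O[Si](CC)(CC)CC)C(C)C | intermediate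
26 | methyl (1R,2R,3R,5R)-3-[(tert-butyldimethylsilyl)oxy]-2-methyl-2-[(2Z)-3-methyl-4-(phenylsulfonyl)but-2-en-1-yl]-5-(propan-2-yl)-5-[(triethylsilyl)oxy]cyclopentane-1-carboxylate | CC(C)(C)[Si](C)(C)O[C@@H]1C[C@@](O[Si](CC)(CC)CC)(C(C)C)[C@H](C(=O)OC)[C@@]1(C)C/C=C(/C)CS(=O)(=O)c1ccccc1 | intermediate
27 | (1R,3R,3aR,8aR)-1-[(tert-butyldimethylsilyl)oxy]-6,8a-dimethyl-5-(phenylsulfonyl)-3-(propan-2-yl)-3-[(triethylsilyl)oxy]-2,3,3a,5,8,8a-hexahydroazulen-4(1H)-one | CC(C)(C)[Si](C)(C)O[C@@H]1C[C@@](O[Si](CC)(CC)CC)(C(C)C)[C@@H]2C(=O)C(S(=O)(=O)c3ccccc3)C(C)=CC[C@]21C | intermediate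
28 | (1R,3R,3aR,8aR)-1-[(tert-butyldimethylsilyl)oxy]-6,8a-dimethyl-3-(propan-2-yl)-3-[(triethylsilyl)oxy]-2,3,3a,5,8,8a-hexahydroazulen-4(1H)-one | CC(C)(C)[Si](C)(C)O[C@@H]1C[C@@](O[Si](CC)(CC)CC)(C(C)C)[C@@H]2C(=O)CC(C)=CC[C@]21C | intermediate
29 | (1R,3R,3aR,8aR)-1-[(tert-butyldimethylsilyl)oxy]-3-hydroxy-6,8a-dimethyl-3-(propan-2-yl)-2,3,3a,5,8,8a-hexahydroazulen-4(1H)-one | CC(C)(C)[Si](C)(C)O[C@@H]1C[C@@](O)(C(C)C)[C@@H]2C(=O)CC(C)=CC[C@]21C | intermediate
30 | (1R,3R,3aS,4S,8aR)-1-[(tert-butyldimethylsilyl)oxy]-6,8a-dimethyl-3-(propan-2-yl)-1,2,3,3a,4,5,8,8a-octahydroazulene-3,4-diol | CC(C)(C)[Si](C)(C)O[C@@H]1C[C@@](O)(C(C)C)[C@@H]2[C@@H](O)CC(C)=CC[C@]21C | intermediate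
31 | 4-methoxybenzoyl chloride | COc1ccc(cc1)C(=O)Cl | starting material
32 | (1R,3R,3aS,4S,8aR)-1-[(tert-butyldimethylsilyl)oxy]-3-hydroxy-6,8a-dimethyl-3-(propan-2-yl)-1,2,3,3a,4,5,8,8a-octahydroazulen-4-yl 4-methoxybenzoate | CC(C)(C)[Si](C)(C)O[C@@H]1C[C@@](O)(C(C)C)[C@@H]2[C@@H](OC(=O)c3ccc(OC)cc3)CC(C)=CC[C@]21C | intermediate
33 | (1R,3R,3aS,4S,8aR)-1,3-dihydroxy-6,8a-dimethyl-3-(propan-2-yl)-1,2,3,3a,4,5,8,8a-octahydroazulen-4-yl 4-methoxybenzoate | O[C@@H]1C[C@@](O)(C(C)C)[C@@H]2[C@@H](OC(=O)c3ccc(OC)cc3)CC(C)=CC[C@]21C | intermediate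
34 | angelic acid, (2Z)-2-methylbut-2-enoic acid | C/C=C(/C)C(=O)O | starting material
35 | (1R,3R,3aS,4S,8aR)-3-hydroxy-4-[(4-methoxybenzoyl)oxy]-6,8a-dimethyl-3-(propan-2-yl)-1,2,3,3a,4,5,8,8a-octahydroazulen-1-yl (2Z)-2-methylbut-2-enoate, CNP0204191.1 | C/C=C(/C)C(=O)O[C@@H]1C[C@@](O)(C(C)C)[C@@H]2[C@@H](OC(=O)c3ccc(OC)cc3)CC(C)=CC[C@]21C | target

**Step count and risks**

Total step count: 24. Longest linear sequence: 21 steps (steps 1–4, then 8–24).

Steps most likely to fail: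

1. Step 17. The carbenoid may be consumed by other pathways: insertion into the isopropyl methine through a six-membered closure, 1,2-shift of a C1 substituent, or attack on a silyl ether oxygen. It may also deliver the C5 ester cis to the isopropyl group. The fallback closes C4–C5 by an intramolecular Reformatsky aldol. It sets out from 19. Bromination of the ester enolate (LiN(iPr)2, then BrCCl2CCl2Br, THF, −78 °C) should give the α-bromo ester F1. PPTS in MeOH should remove the C4 triethylsilyl group to give the bromo alcohol F2. Dess–Martin oxidation should give the isopropyl ketone F3. SmI2 (THF, −78 °C) should then generate the samarium enolate at C5, which adds to the C4 ketone through a chelated transition state to give the cyclopentanol F4 with the hydroxyl cis to the ester. TESOTf and 2,6-lutidine should give the silyl ether F5. K2CO3 in MeOH should remove the pivalate to give the allylic alcohol F6. MsCl and Et3N should give the mesylate F7, and PhSO2Na in DMF brings the sequence back to the route at 26.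

2. Step 18. The crowded C6 ester may resist attack, the allylic anion may acylate through C9 and close a five-membered ketone, or prolonged contact with base may eliminate the C4 silyloxy group. The fallback replaces the acylation by addition to an aldehyde and sets out from 26. iBu2AlH should reduce the ester to the primary alcohol F8. Dess–Martin oxidation should give the aldehyde F9. LiN(SiMe3)2 (1.05 equiv, THF, −78 °C) should deprotonate the accessible sulfone CH2 kinetically, and its anion adds to the much more electrophilic aldehyde to close ring B as the β-hydroxy sulfone F10. A second Dess–Martin oxidation returns to the route at 27.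

3. Step 14. C–N bond formation at C5, next to quaternary C1, may be slow, so that the trifluoroacetyl group is lost by retro-Claisen cleavage before the diazo group is transferred. The fallback makes the diazo group by a Bamford–Stevens elimination and sets out from 19. KN(SiMe3)2 and 2-(phenylsulfonyl)-3-phenyloxaziridine (THF, −78 °C) should hydroxylate the enolate to the α-hydroxy ester F11. Dess–Martin oxidation should give the α-keto ester F12. TsNHNH2 (MeOH, 60 °C) should give the tosylhydrazone F13. Et3N in CH2Cl2 at rt should eliminate p-toluenesulfinate and return to the route at 21.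

**Further compounds**

F1 | step 17 | methyl 2-bromo-4-[(tert-butyldimethylsilyl)oxy]-3,7-dimethyl-3-[(2Z)-3-methyl-4-(pivaloyloxy)but-2-en-1-yl]-6-[(triethylsilyl)oxy]octanoate (C2 epimers, other centres as in 19) | COC(=O)C(Br)[C@@](C)(C/C=C(/C)COC(=O)C(C)(C)C)[C@H](O[Si](C)(C)C(C)(C)C)C[C@@H](O[Si](CC)(CC)CC)C(C)C
F2 | step 17 | methyl 2-bromo-4-[(tert-butyldimethylsilyl)oxy]-6-hydroxy-3,7-dimethyl-3-[(2Z)-3-methyl-4-(pivaloyloxy)but-2-en-1-yl]octanoate | COC(=O)C(Br)[C@@](C)(C/C=C(/C)COC(=O)C(C)(C)C)[C@H](O[Si](C)(C)C(C)(C)C)C[C@@H](O)C(C)C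
F3 | step 17 | methyl 2-bromo-4-[(tert-butyldimethylsilyl)oxy]-3,7-dimethyl-3-[(2Z)-3-methyl-4-(pivaloyloxy)but-2-en-1-yl]-6-oxooctanoate | COC(=O)C(Br)[C@@](C)(C/C=C(/C)COC(=O)C(C)(C)C)[C@H](O[Si](C)(C)C(C)(C)C)CC(=O)C(C)C
F4 | step 17 | methyl (1R,2R,3R,5R)-3-[(tert-butyldimethylsilyl)oxy]-5-hydroxy-2-methyl-2-[(2Z)-3-methyl-4-(pivaloyloxy)but-2-en-1-yl]-5-(propan-2-yl)cyclopentane-1-carboxylate | CC(C)(C)[Si](C)(C)O[C@@H]1C[C@@](O)(C(C)C)[C@H](C(=O)OC)[C@@]1(C)C/C=C(/C)COC(=O)C(C)(C)C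
F5 | step 17 | methyl (1R,2R,3R,5R)-3-[(tert-butyldimethylsilyl)oxy]-2-methyl-2-[(2Z)-3-methyl-4-(pivaloyloxy)but-2-en-1-yl]-5-(propan-2-yl)-5-[(triethylsilyl)oxy]cyclopentane-1-carboxylate | CC(C)(C)[Si](C)(C)O[C@@H]1C[C@@](O[Si](CC)(CC)CC)(C(C)C)[C@H](C(=O)OC)[C@@]1(C)C/C=C(/C)COC(=O)C(C)(C)C
F6 | step 17 | methyl (1R,2R,3R,5R)-3-[(tert-butyldimethylsilyl)oxy]-2-[(2Z)-4-hydroxy-3-methylbut-2-en-1-yl]-2-methyl-5-(propan-2-yl)-5-[(triethylsilyl)oxy]cyclopentane-1-carboxylate | CC(C)(C)[Si](C)(C)O[C@@H]1C[C@@](O[Si](CC)(CC)CC)(C(C)C)[C@H](C(=O)OC)[C@@]1(C)C/C=C(/C)CO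
F7 | step 17 | methyl (1R,2R,3R,5R)-3-[(tert-butyldimethylsilyl)oxy]-2-methyl-2-[(2Z)-3-methyl-4-(methylsulfonyloxy)but-2-en-1-yl]-5-(propan-2-yl)-5-[(triethylsilyl)oxy]cyclopentane-1-carboxylate | CC(C)(C)[Si](C)(C)O[C@@H]1C[C@@](O[Si](CC)(CC)CC)(C(C)C)[C@H](C(=O)OC)[C@@]1(C)C/C=C(/C)COS(C)(=O)=O
F8 | step 18 | primary alcohol from reduction of the ester of 26, [3-[(tert-butyldimethylsilyl)oxy]-2-methyl-2-[(2Z)-3-methyl-4-(phenylsulfonyl)but-2-en-1-yl]-5-(propan-2-yl)-5-[(triethylsilyl)oxy]cyclopentyl]methanol, ring configurations as in 26 | CC(C)(C)[Si](C)(C)O[C@@H]1C[C@@](O[Si](CC)(CC)CC)(C(C)C)[C@H](CO)[C@@]1(C)C/C=C(/C)CS(=O)(=O)c1ccccc1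
F9 | step 18 | corresponding cyclopentanecarbaldehyde, ring configurations as in 26 | CC(C)(C)[Si](C)(C)O[C@@H]1C[C@@](O[Si](CC)(CC)CC)(C(C)C)[C@H](C=O)[C@@]1(C)C/C=C(/C)CS(=O)(=O)c1ccccc1
F10 | step 18 | 1-[(tert-butyldimethylsilyl)oxy]-6,8a-dimethyl-5-(phenylsulfonyl)-3-(propan-2-yl)-3-[(triethylsilyl)oxy]-1,2,3,3a,4,5,8,8a-octahydroazulen-4-ol (epimers at C4 and C5 of the azulene, other centres as in 27) | CC(C)(C)[Si](C)(C)O[C@@H]1C[C@@](O[Si](CC)(CC)CC)(C(C)C)[C@@H]2C(O)C(S(=O)(=O)c3ccccc3)C(C)=CC[C@]21C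
F11 | step 14 | methyl 4-[(tert-butyldimethylsilyl)oxy]-2-hydroxy-3,7-dimethyl-3-[(2Z)-3-methyl-4-(pivaloyloxy)but-2-en-1-yl]-6-[(triethylsilyl)oxy]octanoate (C2 epimers, other centres as in 19) | COC(=O)C(O)[C@@](C)(C/C=C(/C)COC(=O)C(C)(C)C)[C@H](O[Si](C)(C)C(C)(C)C)C[C@@H](O[Si](CC)(CC)CC)C(C)C
F12 | step 14 | methyl 4-[(tert-butyldimethylsilyl)oxy]-3,7-dimethyl-3-[(2Z)-3-methyl-4-(pivaloyloxy)but-2-en-1-yl]-2-oxo-6-[(triethylsilyl)oxy]octanoate (centres as in 19) | COC(=O)C(=O)[C@@](C)(C/C=C(/C)COC(=O)C(C)(C)C)[C@H](O[Si](C)(C)C(C)(C)C)C[C@@H](O[Si](CC)(CC)CC)C(C)C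
F13 | step 14 | 4-methylbenzenesulfonylhydrazone of F12 | COC(=O)C(=NNS(=O)(=O)c1ccc(C)cc1)[C@@](C)(C/C=C(/C)COC(=O)C(C)(C)C)[C@H](O[Si](C)(C)C(C)(C)C)C[C@@H](O[Si](CC)(CC)CC)C(C)C
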